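**Retrosynthetic overview**
1. Target ⇒ macrolactone 22: the tetrahydropyran is the last ring, closed by 6-exo opening of a C12–C13 epoxide by the C3 oxygen (lactone opened and re-closed in the same flask).
2. 22 ⇒ bromo aldehyde 20: one CrCl2-mediated intramolecular allylation/lactonisation closes the 14-membered carbocycle (C1–C2 bond) and the cis α-methylene-γ-lactone together (key step).
3. 20 ⇒ skipped enyne 14 (copper coupling of alkyne 7 with allylic bromide 13), followed by Shi epoxidation, Lindlar reduction, α-benzoyloxylation and SN2′ bromination.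
4. 7 ⇐ (S)-citronellol (C4 from the pool, C8 by Sharpless epoxidation/hydride opening); 13 ⇐ 4-methylpent-3-en-1-ol + methyl acrylate (Morita–Baylis–Hillman, SeO2 oxidation).
5. Ring order: 14-membered carbocycle and γ-lactone in one operation, then the tetrahydropyran.

Assumption: cembrane numbering is used for the macrocycles (ring C1–C14; C15 = acrylate α-carbon, C16 = carboxyl carbon, C17 = exocyclic CH2; methyls on C4, C8, C12), so the target is (1R,2S,3R,4S,8R,9Z,12S,13R)-3,13-epoxy-8,12-dihydroxycembra-9,15(17)-dien-16,2-olide.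

**Route**

Step 1
Reactants: 1 (S)-citronellol [(3S)-3,7-dimethyloct-6-en-1-ol]
Product: 2 tert-butyl{[(3S)-3,7-dimethyloct-6-en-1-yl]oxy}dimethylsilane
Conditions: TBSCl, imidazole, CH2Cl2, 0 → 23 °C
Reagents that add atoms: tert-butyl(chloro)dimethylsilane, CC(C)(C)[Si](C)(C)Cl
Why: Silyl ether protection of the only hydroxyl masks the future C2 aldehyde through the hydride step and touches no stereocentre.

Step 2
Reactants: 2 tert-butyl{[(3S)-3,7-dimethyloct-6-en-1-yl]oxy}dimethylsilane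
Product: 3 (2E,6S)-8-{[tert-butyl(dimethyl)silyl]oxy}-2,6-dimethyloct-2-en-1-ol
Conditions: SeO2 (0.5 equiv), t-BuOOH (3 equiv), CH2Cl2, 23 °C
Reagents that add atoms: selenium dioxide, O=[Se]=O; tert-butyl hydroperoxide, CC(C)(C)OO
Why: SeO2-catalysed allylic oxidation (Sharpless–Umbreit ene/[2,3]-sigmatropic sequence) hydroxylates the (E)-methyl of the trisubstituted alkene selectively, giving the (E)-2-methyl allylic alcohol without touching the C6 stereocentre.

Step 3
Reactants: 3 (2E,6S)-8-{[tert-butyl(dimethyl)silyl]oxy}-2,6-dimethyloct-2-en-1-ol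
Product: 4 {(2S,3S)-3-[(3S)-5-{[tert-butyl(dimethyl)silyl]oxy}-3-methylpentyl]-2-methyloxiran-2-yl}methanol
Conditions: Ti(OiPr)4 (10 mol %), L-(+)-diethyl tartrate (12 mol %), t-BuOOH, 4 Å molecular sieves, CH2Cl2, −20 °C
Reagents that add atoms: tert-butyl hydroperoxide, CC(C)(C)OO
Why: Sharpless asymmetric epoxidation with L-(+)-diethyl tartrate delivers oxygen to the face of the (E)-2-methyl allylic alcohol that gives the (2S,3S)-epoxy alcohol, fixing the future C8 carbinol centre under reagent control.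

Step 4
Reactants: 4 {(2S,3S)-3-[(3S)-5-{[tert-butyl(dimethyl)silyl]oxy}-3-methylpentyl]-2-methyloxiran-2-yl}methanol
Product: 5 (2R,6S)-8-{[tert-butyl(dimethyl)silyl]oxy}-2,6-dimethyloctane-1,2-diol
Conditions: LiAlH4, THF, 0 → 23 °C
Reagents that add atoms: none
Why: Hydride opening of the 2,3-epoxy alcohol by SN2 attack at the less substituted C3 (C2 is fully substituted) leaves the C2–O bond intact, so the tertiary carbinol keeps the configuration set in step 3 (2R only by the priority rules) and the silyl ether survives.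

Step 5
Reactants: 5 (2R,6S)-8-{[tert-butyl(dimethyl)silyl]oxy}-2,6-dimethyloctane-1,2-diol
Product: 6 (2R,6S)-8-{[tert-butyl(dimethyl)silyl]oxy}-2-hydroxy-2,6-dimethyloctanal
Conditions: IBX, DMSO, 23 °C
Reagents that add atoms: none
Why: IBX oxidation converts the primary hydroxyl of the 1,2-diol into the aldehyde without glycol cleavage, and the quaternary α-carbon cannot epimerise.

Step 6
Reactants: 6 (2R,6S)-8-{[tert-butyl(dimethyl)silyl]oxy}-2-hydroxy-2,6-dimethyloctanal
Product: 7 (3R,7S)-9-{[tert-butyl(dimethyl)silyl]oxy}-3,7-dimethylnon-1-yn-3-ol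
Conditions: dimethyl (1-diazo-2-oxopropyl)phosphonate, K2CO3, MeOH, 0 → 23 °C
Reagents that add atoms: dimethyl (1-diazo-2-oxopropyl)phosphonate, CC(=O)C(=[N+]=[N-])P(=O)(OC)OC
Why: Seyferth–Gilbert homologation (Ohira–Bestmann variant) turns the non-enolisable α-hydroxy aldehyde into the terminal alkyne under mild conditions that leave the silyl ether and the tertiary carbinol centre alone.

Step 7
Reactants: 8 4-methylpent-3-en-1-ol
Product: 9 4-methylpent-3-enal
Conditions: IBX, EtOAc, 75 °C; filtered solution used directly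
Reagents that add atoms: none
Why: IBX oxidation under neutral conditions gives the β,γ-unsaturated aldehyde without moving the alkene into conjugation.

Step 8
Reactants: 9 4-methylpent-3-enal; 10 methyl acrylate
Product: 11 methyl 3-hydroxy-6-methyl-2-methylidenehept-5-enoate (racemic)
Conditions: DABCO (30 mol %), MeOH, 23 °C, 3 d
Reagents that add atoms: none
Why: Morita–Baylis–Hillman reaction (ammonium enolate of the acrylate adds to the aldehyde, then elimination of DABCO); the carbinol centre is left racemic on purpose because it becomes sp2 in step 17.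

Step 9
Reactants: 11 methyl 3-hydroxy-6-methyl-2-methylidenehept-5-enoate
Product: 12 methyl (5E)-3,7-dihydroxy-6-methyl-2-methylidenehept-5-enoate (racemic)
Conditions: SeO2 (0.5 equiv), t-BuOOH (3 equiv), CH2Cl2, 23 °C
Reagents that add atoms: selenium dioxide, O=[Se]=O; tert-butyl hydroperoxide, CC(C)(C)OO
Why: SeO2 allylic oxidation again takes the (E)-methyl of the electron-rich trisubstituted alkene, while the electron-poor acrylate alkene does not undergo the ene step.

Step 10
Reactants: 12 methyl (5E)-3,7-dihydroxy-6-methyl-2-methylidenehept-5-enoate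
Product: 13 methyl (5E)-7-bromo-3-hydroxy-6-methyl-2-methylidenehept-5-enoate (racemic)
Conditions: CBr4 (1.05 equiv), PPh3 (1.05 equiv), CH2Cl2, −40 °C
Reagents that add atoms: tetrabromomethane, BrC(Br)(Br)Br
Why: Appel bromination with one equivalent at low temperature takes the unhindered primary allylic alcohol in preference to the hindered secondary Baylis–Hillman alcohol and proceeds by direct SN2 displacement, so the (E)-alkene is kept.

Step 11
Reactants: 7 (3R,7S)-9-{[tert-butyl(dimethyl)silyl]oxy}-3,7-dimethylnon-1-yn-3-ol; 13 methyl (5E)-7-bromo-3-hydroxy-6-methyl-2-methylidenehept-5-enoate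
Product: 14 methyl (3RS,5E,10R,14S)-16-{[tert-butyl(dimethyl)silyl]oxy}-3,10-dihydroxy-6,10,14-trimethyl-2-methylidenehexadec-5-en-8-ynoate
Conditions: CuI (20 mol %), K2CO3, Bu4NBr (20 mol %), DMF, 23 °C
Reagents that add atoms: none
Why: Copper-mediated sp–sp3 coupling of a terminal alkyne with an allylic bromide (copper acetylide attacks the primary carbon) forms the C10–C11 bond as a skipped enyne under conditions mild enough for the acrylate and the free hydroxyls; no stereocentre is formed.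

Step 12
Reactants: 14 methyl (3RS,5E,10R,14S)-16-{[tert-butyl(dimethyl)silyl]oxy}-3,10-dihydroxy-6,10,14-trimethyl-2-methylidenehexadec-5-en-8-ynoate
Product: 15 methyl (3RS,5S,6S,10R,14S)-16-{[tert-butyl(dimethyl)silyl]oxy}-5,6-epoxy-3,10-dihydroxy-6,10,14-trimethyl-2-methylidenehexadec-8-ynoate
Conditions: 1,2:4,5-di-O-isopropylidene-β-L-erythro-2,3-hexodiulo-2,6-pyranose (enantiomer of the Shi ketone, 30 mol %), Oxone (2KHSO5·KHSO4·K2SO4), K2CO3, Bu4NHSO4, MeCN/dimethoxymethane/aqueous Na2B4O7 buffer (pH 10.5), 0 °C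
Reagents that add atoms: potassium peroxymonosulfate, [K+].[O-]S(=O)(=O)OO
Why: Shi asymmetric epoxidation: the chiral dioxirane epoxidises only the electron-rich trisubstituted (E)-alkene (acrylate and alkyne are inert) through the spiro transition state, and the L-fructose-derived ketone gives the (5S,6S)-epoxide, the future C13/C12 centres, under catalyst control.

Step 13
Reactants: 15 methyl (3RS,5S,6S,10R,14S)-16-{[tert-butyl(dimethyl)silyl]oxy}-5,6-epoxy-3,10-dihydroxy-6,10,14-trimethyl-2-methylidenehexadec-8-ynoate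
Product: 16 methyl (3RS,5S,6S,8Z,10R,14S)-16-{[tert-butyl(dimethyl)silyl]oxy}-5,6-epoxy-3,10-dihydroxy-6,10,14-trimethyl-2-methylidenehexadec-8-enoate
Conditions: H2 (1 atm), Pd on CaCO3 poisoned with Pb(OAc)2, quinoline, EtOAc, 23 °C
Reagents that add atoms: none
Why: Lindlar semihydrogenation adds H2 syn to the alkyne and stops at the (Z)-alkene, the poisoned catalyst leaving the acrylate and the epoxide untouched.

Step 14
Reactants: 16 methyl (3RS,5S,6S,8Z,10R,14S)-16-{[tert-butyl(dimethyl)silyl]oxy}-5,6-epoxy-3,10-dihydroxy-6,10,14-trimethyl-2-methylidenehexadec-8-enoate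
Product: 17 methyl (3RS,5S,6S,8Z,10R,14S)-5,6-epoxy-3,10,16-trihydroxy-6,10,14-trimethyl-2-methylidenehexadec-8-enoate
Conditions: Bu4NF, AcOH (1:1), THF, 0 → 23 °C
Reagents that add atoms: none
Why: Fluoride-mediated desilylation, buffered with AcOH so that neither the acrylate nor the epoxide meets a free alkoxide, releases the primary alcohol.

Step 15
Reactants: 17 methyl (3RS,5S,6S,8Z,10R,14S)-5,6-epoxy-3,10,16-trihydroxy-6,10,14-trimethyl-2-methylidenehexadec-8-enoate
Product: 18 methyl (3RS,5S,6S,8Z,10R,14S)-5,6-epoxy-3,10-dihydroxy-6,10,14-trimethyl-2-methylidene-16-oxohexadec-8-enoate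
Conditions: TEMPO (10 mol %), PhI(OAc)2 (1.1 equiv), CH2Cl2, 23 °C
Reagents that add atoms: none
Why: TEMPO/PhI(OAc)2 oxidation (oxoammonium catalysis) is selective for the primary alcohol over the secondary and tertiary ones and stops at the aldehyde.

Step 16
Reactants: 18 methyl (3RS,5S,6S,8Z,10R,14S)-5,6-epoxy-3,10-dihydroxy-6,10,14-trimethyl-2-methylidene-16-oxohexadec-8-enoate
Product: 19 methyl (3RS,5S,6S,8Z,10R,14S,15R)-15-(benzoyloxy)-5,6-epoxy-3,10-dihydroxy-6,10,14-trimethyl-2-methylidene-16-oxohexadec-8-enoate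
Conditions: (R)-2-[diphenyl(trimethylsilyloxy)methyl]pyrrolidine (20 mol %), dibenzoyl peroxide (1.2 equiv), hydroquinone (10 mol %), THF, 0 °C
Reagents that add atoms: dibenzoyl peroxide, O=C(OOC(=O)c1ccccc1)c1ccccc1
Why: Enamine organocatalysis (α-benzoyloxylation of an aldehyde): the bulky group of the (R)-diarylprolinol silyl ether shields one face of the anti (E)-enamine, so the peroxide oxygen is delivered to the other face and C15 is set as R under catalyst control next to the existing 14S centre.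

Step 17
Reactants: 19 methyl (3RS,5S,6S,8Z,10R,14S,15R)-15-(benzoyloxy)-5,6-epoxy-3,10-dihydroxy-6,10,14-trimethyl-2-methylidene-16-oxohexadec-8-enoate
Product: 20 methyl (2Z,5S,6S,8Z,10R,14S,15R)-15-(benzoyloxy)-2-(bromomethyl)-5,6-epoxy-10-hydroxy-6,10,14-trimethyl-16-oxohexadeca-2,8-dienoate
Conditions: N-bromosuccinimide, Me2S, CH2Cl2, −20 → 0 °C
Reagents that add atoms: N-bromosuccinimide, O=C1CCC(=O)N1Br
Why: Corey–Kim-type activation of the Baylis–Hillman alcohol followed by SN2′ attack of bromide gives the (Z)-2-(bromomethyl)enoate (the preferred trisubstituted enoate geometry), removing the epimeric carbinol centre under neutral conditions that spare the aldehyde, benzoate, epoxide and hindered tertiary alcohol.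

Step 18
Reactants: 20 methyl (2Z,5S,6S,8Z,10R,14S,15R)-15-(benzoyloxy)-2-(bromomethyl)-5,6-epoxy-10-hydroxy-6,10,14-trimethyl-16-oxohexadeca-2,8-dienoate
Product: 22 (1R,2S,3R,4S,8R,9Z,12S,13S)-3-(benzoyloxy)-12,13-epoxy-8-hydroxycembra-9,15(17)-dien-16,2-olide, via macrocyclic hydroxy ester chromium alkoxide 21 (not isolated)
Conditions: CrCl2 (6 equiv), THF, 23 °C, slow addition of 20 to a final 0.002 M, then 6 h
Reagents that add atoms: none
Why: Intramolecular Nozaki–Hiyama (Barbier-type) allylation with lactonisation (Dreiding–Schmidt-type α-methylene-γ-lactone annulation): the allylchromium from the 2-(bromomethyl)enoate adds through its γ-carbon in a chair Zimmerman–Traxler transition state in which the (Z)-allyl unit holds C14 axial (1,2-syn, hence the cis-fused lactone) while polar Felkin–Anh attack anti to the C3 benzoate gives the 2,3-anti relationship, so C1 (R) and C2 (S) are set together as the 14-membered ring closes and the chromium alkoxide expels methoxide to close the lactone.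

Step 19
Reactants: 22 (1R,2S,3R,4S,8R,9Z,12S,13S)-3-(benzoyloxy)-12,13-epoxy-8-hydroxycembra-9,15(17)-dien-16,2-olide
Product: 25 (1R,2S,3R,4S,8R,9Z,12S,13R)-3,13-epoxy-8,12-dihydroxycembra-9,15(17)-dien-16,2-olide (target), via epoxy trihydroxy acid lithium salt 23 (not isolated), via tetrahydropyran hydroxy acid 24 (not isolated)
Conditions: LiOH (6 equiv), DMSO/H2O 4:1, 23 → 45 °C; then 0.5 M HCl to pH 4, 0 → 23 °C
Reagents that add atoms: none
Why: Saponification, intramolecular epoxide opening and relactonisation: hydroxide cleaves the benzoate and opens the lactone to the carboxylate (a poor Michael acceptor), the C3 alkoxide attacks C13 in a 6-exo-tet SN2 closure with inversion (13S → 13R) that gives the 2,6-cis tetrahydropyran and the C12 tertiary alcohol, and mild acid recloses the cis γ-lactone; any benzoyl migration in 22 is harmless because every ester is cleaved.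

**Compound list**

1 | (S)-citronellol, (3S)-3,7-dimethyloct-6-en-1-ol | CC(C)=CCC[C@H](C)CCO | starting material
2 | tert-butyl{[(3S)-3,7-dimethyloct-6-en-1-yl]oxy}dimethylsilane | CC(C)=CCC[C@H](C)CCO[Si](C)(C)C(C)(C)C | intermediate
3 | (2E,6S)-8-{[tert-butyl(dimethyl)silyl]oxy}-2,6-dimethyloct-2-en-1-ol | OC/C(C)=C/CC[C@H](C)CCO[Si](C)(C)C(C)(C)C | intermediate
4 | {(2S,3S)-3-[(3S)-5-{[tert-butyl(dimethyl)silyl]oxy}-3-methylpentyl]-2-methyloxiran-2-yl}methanol | OC[C@]1(C)O[C@H]1CC[C@H](C)CCO[Si](C)(C)C(C)(C)C | intermediate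
5 | (2R,6S)-8-{[tert-butyl(dimethyl)silyl]oxy}-2,6-dimethyloctane-1,2-diol | OC[C@](C)(O)CCC[C@H](C)CCO[Si](C)(C)C(C)(C)C | intermediate
6 | (2R,6S)-8-{[tert-butyl(dimethyl)silyl]oxy}-2-hydroxy-2,6-dimethyloctanal | O=C[C@](C)(O)CCC[C@H](C)CCO[Si](C)(C)C(C)(C)C | intermediate
7 | (3R,7S)-9-{[tert-butyl(dimethyl)silyl]oxy}-3,7-dimethylnon-1-yn-3-ol | C#C[C@](C)(O)CCC[C@H](C)CCO[Si](C)(C)C(C)(C)C | intermediate
8 | 4-methylpent-3-en-1-ol | CC(C)=CCCO | starting material
9 | 4-methylpent-3-enal | CC(C)=CCC=O | intermediate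
10 | methyl acrylate | C=CC(=O)OC | starting material
11 | methyl 3-hydroxy-6-methyl-2-methylidenehept-5-enoate (racemic) | COC(=O)C(=C)C(O)CC=C(C)C | intermediate
12 | methyl (5E)-3,7-dihydroxy-6-methyl-2-methylidenehept-5-enoate (racemic) | COC(=O)C(=C)C(O)C/C=C(\C)CO | intermediate
13 | methyl (5E)-7-bromo-3-hydroxy-6-methyl-2-methylidenehept-5-enoate (racemic) | COC(=O)C(=C)C(O)C/C=C(\C)CBr | intermediate
14 | methyl (3RS,5E,10R,14S)-16-{[tert-butyl(dimethyl)silyl]oxy}-3,10-dihydroxy-6,10,14-trimethyl-2-methylidenehexadec-5-en-8-ynoate (both C3 epimers) | COC(=O)C(=C)C(O)C/C=C(\C)CC#C[C@](C)(O)CCC[C@H](C)CCO[Si](C)(C)C(C)(C)C | intermediate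
15 | methyl (3RS,5S,6S,10R,14S)-16-{[tert-butyl(dimethyl)silyl]oxy}-5,6-epoxy-3,10-dihydroxy-6,10,14-trimethyl-2-methylidenehexadec-8-ynoate | COC(=O)C(=C)C(O)C[C@@H]1O[C@@]1(C)CC#C[C@](C)(O)CCC[C@H](C)CCO[Si](C)(C)C(C)(C)C | intermediate
16 | methyl (3RS,5S,6S,8Z,10R,14S)-16-{[tert-butyl(dimethyl)silyl]oxy}-5,6-epoxy-3,10-dihydroxy-6,10,14-trimethyl-2-methylidenehexadec-8-enoate | COC(=O)C(=C)C(O)C[C@@H]1O[C@@]1(C)C/C=C\[C@](C)(O)CCC[C@H](C)CCO[Si](C)(C)C(C)(C)C | intermediate
17 | methyl (3RS,5S,6S,8Z,10R,14S)-5,6-epoxy-3,10,16-trihydroxy-6,10,14-trimethyl-2-methylidenehexadec-8-enoate | COC(=O)C(=C)C(O)C[C@@H]1O[C@@]1(C)C/C=C\[C@](C)(O)CCC[C@H](C)CCO | intermediate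
18 | methyl (3RS,5S,6S,8Z,10R,14S)-5,6-epoxy-3,10-dihydroxy-6,10,14-trimethyl-2-methylidene-16-oxohexadec-8-enoate | COC(=O)C(=C)C(O)C[C@@H]1O[C@@]1(C)C/C=C\[C@](C)(O)CCC[C@H](C)CC=O | intermediate
19 | methyl (3RS,5S,6S,8Z,10R,14S,15R)-15-(benzoyloxy)-5,6-epoxy-3,10-dihydroxy-6,10,14-trimethyl-2-methylidene-16-oxohexadec-8-enoate | COC(=O)C(=C)C(O)C[C@@H]1O[C@@]1(C)C/C=C\[C@](C)(O)CCC[C@H](C)[C@@H](OC(=O)c1ccccc1)C=O | intermediate
20 | methyl (2Z,5S,6S,8Z,10R,14S,15R)-15-(benzoyloxy)-2-(bromomethyl)-5,6-epoxy-10-hydroxy-6,10,14-trimethyl-16-oxohexadeca-2,8-dienoate | COC(=O)/C(CBr)=C/C[C@@H]1O[C@@]1(C)C/C=C\[C@](C)(O)CCC[C@H](C)[C@@H](OC(=O)c1ccccc1)C=O | intermediate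
21 | methyl 2-[(1R,2S,3R,4S,8R,9Z,12S,13S)-3-(benzoyloxy)-12,13-epoxy-2,8-dihydroxy-4,8,12-trimethylcyclotetradec-9-en-1-yl]prop-2-enoate, present as its chromium alkoxide at O2 and drawn as the free alcohol | O[C@@H]1[C@H](OC(=O)c2ccccc2)[C@@H](C)CCC[C@@](C)(O)/C=C\C[C@]3(C)O[C@H]3C[C@@H]1C(=C)C(=O)OC | intermediate (not isolated)
22 | (1R,2S,3R,4S,8R,9Z,12S,13S)-3-(benzoyloxy)-12,13-epoxy-8-hydroxycembra-9,15(17)-dien-16,2-olide | C=C1C(=O)O[C@@H]2[C@H](OC(=O)c3ccccc3)[C@@H](C)CCC[C@@](C)(O)/C=C\C[C@]4(C)O[C@H]4C[C@H]12 | intermediate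
23 | (1R,2S,3R,4S,8R,9Z,12S,13S)-12,13-epoxy-2,3,8-trihydroxycembra-9,15(17)-dien-16-oic acid, present as its lithium salt and drawn as the acid | O[C@@H]1[C@H](O)[C@@H](C)CCC[C@@](C)(O)/C=C\C[C@]2(C)O[C@H]2C[C@@H]1C(=C)C(=O)O | intermediate (not isolated)
24 | (1R,2S,3R,4S,8R,9Z,12S,13R)-3,13-epoxy-2,8,12-trihydroxycembra-9,15(17)-dien-16-oic acid | O[C@@H]1[C@@H]2O[C@H](C[C@@H]1C(=C)C(=O)O)[C@@](C)(O)C/C=C\[C@](C)(O)CCC[C@@H]2C | intermediate (not isolated)
25 | (1R,2S,3R,4S,8R,9Z,12S,13R)-3,13-epoxy-8,12-dihydroxycembra-9,15(17)-dien-16,2-olide | C=C1C(=O)O[C@@H]2[C@@H]3O[C@H](C[C@H]12)[C@@](C)(O)C/C=C\[C@](C)(O)CCC[C@@H]3C | target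

**Counts and risks**

Total step count: 19. Longest linear sequence: 15 steps (steps 1–6 and 11–19, from (S)-citronellol).

Most likely to fail:

1. Step 18 (macro-allylation/lactonisation). Risks are oligomerisation and incomplete control of C1/C2 in a 14-membered transition state. The fallback sets out from 19 and comes back at 22, and forms the same bond with an isolable allylboron reagent instead of a low-valent metal. Acetylation of 19 (Ac2O, pyridine, DMAP cat., 0 °C) gives the allylic acetate F1. Borylation of F1 with B2pin2 and Pd2(dba)3 (cat., toluene, 50 °C, through a π-allylpalladium) gives the (E)-allylboronate F2, whose geometry can be checked before the ring is closed. Heating F2 at high dilution (toluene, 80 °C) closes the carbocycle by intramolecular allylboration through a closed chair, and the borate lactonises on work-up to 22.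

2. Step 19 (base-mediated tetrahydropyran closure with the exo-methylene acid exposed). Risks are conjugate addition to the α-methylene unit before the lactone opens, or incomplete 6-exo closure. The fallback sets out from 22 and comes back at 25, keeping the lactone closed and masked. Dimethylamine (THF, 0 °C) adds to the exocyclic alkene to give the dimethylamine adduct F3. K2CO3 in MeOH (40 °C) removes the benzoate, and the C3 alkoxide opens the epoxide to the amino tetrahydropyran F4. MeI (MeCN) gives the ammonium iodide F5, and aqueous NaHCO3 eliminates trimethylamine to restore the α-methylene lactone 25.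

3. Step 12 (Shi epoxidation: face selectivity and a C3 epimer mixture that hides the diastereomer ratio). The fallback sets out from 11 (and uses 7) and comes back at 17; it sets the epoxide before the two halves are joined and replaces the copper coupling by a triflate displacement. TBSOTf/2,6-lutidine converts 11 into the silyl ether F6, and SeO2/t-BuOOH gives the allylic alcohol F7. Sharpless epoxidation (Ti(OiPr)4, L-(+)-diethyl tartrate, t-BuOOH) gives the (2S,3S)-epoxy alcohol F8. Tf2O/2,6-lutidine (−78 °C) gives the triflate F9, which is displaced in the same flask by the dilithio derivative F10 of 7 (n-BuLi, 2 equiv, THF/DMPU, −78 °C) to give the epoxy enyne F11. Lindlar reduction gives the (Z)-alkene F12, and Bu4NF removes both silyl ethers to give 17.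

Further compounds
F1 | step 18 | methyl (3RS,5S,6S,8Z,10R,14S,15R)-3-acetoxy-15-(benzoyloxy)-5,6-epoxy-10-hydroxy-6,10,14-trimethyl-2-methylidene-16-oxohexadec-8-enoate | COC(=O)C(=C)C(OC(C)=O)C[C@@H]1O[C@@]1(C)C/C=C\[C@](C)(O)CCC[C@H](C)[C@@H](OC(=O)c1ccccc1)C=O
F2 | step 18 | methyl (2E,5S,6S,8Z,10R,14S,15R)-15-(benzoyloxy)-5,6-epoxy-10-hydroxy-6,10,14-trimethyl-16-oxo-2-[(4,4,5,5-tetramethyl-1,3,2-dioxaborolan-2-yl)methyl]hexadeca-2,8-dienoate | COC(=O)/C(CB1OC(C)(C)C(C)(C)O1)=C/C[C@@H]2O[C@@]2(C)C/C=C\[C@](C)(O)CCC[C@H](C)[C@@H](OC(=O)c2ccccc2)C=O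
F3 | step 19 | (1R,2S,3R,4S,8R,9Z,12S,13S,15RS)-3-(benzoyloxy)-17-(dimethylamino)-12,13-epoxy-8-hydroxycembr-9-en-16,2-olide | CN(C)CC1C(=O)O[C@@H]2[C@H](OC(=O)c3ccccc3)[C@@H](C)CCC[C@@](C)(O)/C=C\C[C@]4(C)O[C@H]4C[C@H]12
F4 | step 19 | (1R,2S,3R,4S,8R,9Z,12S,13R,15RS)-17-(dimethylamino)-3,13-epoxy-8,12-dihydroxycembr-9-en-16,2-olide | CN(C)CC1C(=O)O[C@@H]2[C@@H]3O[C@H](C[C@H]12)[C@@](C)(O)C/C=C\[C@](C)(O)CCC[C@@H]3C
F5 | step 19 | trimethylammonium iodide of F4 (N-methylated at the C17 amine) | C[N+](C)(C)CC1C(=O)O[C@@H]2[C@@H]3O[C@H](C[C@H]12)[C@@](C)(O)C/C=C\[C@](C)(O)CCC[C@@H]3C.[I-]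
F6 | step 12 | methyl 3-{[tert-butyl(dimethyl)silyl]oxy}-6-methyl-2-methylidenehept-5-enoate (racemic) | COC(=O)C(=C)C(O[Si](C)(C)C(C)(C)C)CC=C(C)C
F7 | step 12 | methyl (5E)-3-{[tert-butyl(dimethyl)silyl]oxy}-7-hydroxy-6-methyl-2-methylidenehept-5-enoate | COC(=O)C(=C)C(O[Si](C)(C)C(C)(C)C)C/C=C(\C)CO
F8 | step 12 | methyl (3RS)-3-{[tert-butyl(dimethyl)silyl]oxy}-4-[(2S,3S)-3-(hydroxymethyl)-3-methyloxiran-2-yl]-2-methylidenebutanoate | COC(=O)C(=C)C(O[Si](C)(C)C(C)(C)C)C[C@@H]1O[C@@]1(C)CO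
F9 | step 12 | trifluoromethanesulfonate of F8 at the primary hydroxyl | COC(=O)C(=C)C(O[Si](C)(C)C(C)(C)C)C[C@@H]1O[C@@]1(C)COS(=O)(=O)C(F)(F)F
F10 | step 12 | dilithio derivative of 7 (lithium acetylide and lithium alkoxide) | [Li]C#C[C@](C)(O[Li])CCC[C@H](C)CCO[Si](C)(C)C(C)(C)C
F11 | step 12 | 3-O-tert-butyldimethylsilyl ether of 15 | COC(=O)C(=C)C(O[Si](C)(C)C(C)(C)C)C[C@@H]1O[C@@]1(C)CC#C[C@](C)(O)CCC[C@H](C)CCO[Si](C)(C)C(C)(C)C
F12 | step 12 | 3-O-tert-butyldimethylsilyl ether of 16 | COC(=O)C(=C)C(O[Si](C)(C)C(C)(C)C)C[C@@H]1O[C@@]1(C)C/C=C\[C@](C)(O)CCC[C@H](C)CCO[Si](C)(C)C(C)(C)C
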